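The 4 questions come down to one decision about the maple flask: what to do to it at 80 min.

| flask | Q | Z | temperature | remark | time |
|---|---|---|---|---|---|
| maple | 0.16 M | 0.73 mol% | 5 °C | the very flask that is asked about, followed so far |  |
| alder | 0.080 M | 0.73 mol% | −10 °C | run made earlier |  |
| flask | 0.16 M | 0.73 mol% | 5 °C |  | 80 min |

| run | time / min | D / % | Q / % |
|---|---|---|---|
| maple | 12.0 | 10.1 | 86.1 |
| maple | 25.0 | 12.8 | 76.4 |
| maple | 40.0 | 16.9 | 70.3 |
| maple | 50.0 | 17.1 | 67.1 |
| maple | 60.0 | 18.3 | 65.1 |
| alder | 6.00 | 1.4 | 98.5 |
| alder | 15.0 | 1.7 | 97.3 |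
| alder | 30.0 | 5.6 | 94.7 |
| alder | 50.0 | 6.9 | 91.7 |
| alder | 60.0 | 7.9 | 89.6 |

(each reading ± 0.5 percentage points)

- Friday's: at 80 min add Z, 100% of the amount charged, then wait 2.5 h
- Tuesday's: at 80 min raise the temperature by 20 K, then wait 2.5 h
- Sunday's: change nothing and wait 2.5 h more
- Saturday's: at 80 min take out 90% of the D then present, then wait 2.5 h

- D, in percent of the Q first charged, at 80 min
- the remedy with the largest gain of D, or "none" below 2 percentage points (Friday's / Tuesday's / Sunday's / Saturday's / none)
- D present, with what was taken out counted in, in percent of the Q first charged, after Friday's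
- D present, with what was taken out counted in, in percent of the Q first charged, after Saturday's

- D taken out counts as made
- additions bring no volume worth counting

The maple readings show what kind of slowing I must plan for. Of the Q lost by 12.0 min, 72.7% stood as D, but of the Q lost between 40.0 min and 60.0 min, 26.9% did, which is less. From that falling share I read D as coming to a stop against its neighbours, thermodynamic rather than kinetic control.

I therefore reckon from both ends. The maple readings show D at 10.1% by 12.0 min and gaining 1.4 percentage points over the last 20.0 min, and carrying that last gain forward once joins them at 19.7%, the standing share: my estimate of D's share of the material in the maple flask at 80 min.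

I expect more Z or more waiting to leave that share where it stands in the maple flask, so by my reckoning Friday's and Sunday's should gain less than 2 points. Removal is different: if the material left after Saturday's refills to the same share, the count is what was taken out plus the share of the remainder, 33.9%. The maple reading at 12.0 min already stands at half the share, and that time is short against 2.5 h, so I expect the refill to have time. Tuesday's I leave unsized, since the alder run, colder and also more dilute, shows D still climbing at its last reading. I commit to Saturday's.

The forecast differs: “The ln(Q) increments fit a dying catalyst”. It gives 20.4% at 80 min, 35% after Friday's and 22.1% after Saturday's, and it names Friday's.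

The flask gives 19.7% at 80 min, 19.4% after Friday's and 33.5% after Saturday's, so Saturday's wins with 14 points. The loss of Z to J changes D at 80 min by nothing. The standing share of 19.7% gave 33.9% through the refill reckoning, against the 33.5% of the flask.

    Q ⇌ D (K = 0.350, k = 0.0130 min⁻¹, Ea = 79.0 kJ mol⁻¹, ΔH = −27.0 kJ mol⁻¹)
    D ⇌ X (K = 0.620, k = 0.0550 min⁻¹, Ea = 72.0 kJ mol⁻¹, ΔH = 13.0 kJ mol⁻¹)
    X ⇌ G (K = 1.80, k = 8.60 × 10⁻⁴ min⁻¹, Ea = 100 kJ mol⁻¹, ΔH = 18.0 kJ mol⁻¹)
    G ⇌ Q (k = 0.00340 min⁻¹, Ea = 80.0 kJ mol⁻¹)
    2 Z → J (k = 6.20 L mol⁻¹ min⁻¹, Ea = 46.0 kJ mol⁻¹)
    (constants at 5 °C)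

Kept at 30 °C, the same charge has standing ratios of D to Q 0.134, X to D 0.986 and G to X 3.42, which make the standing share 7.79%. That flask computes to 7.79% of D at 80 min.

(The data were generated by integration from invented constants; scatter was added.)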